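## Retrosynthetic overview

1. The free acid and the benzoate come last: target ⇐ 2-(trimethylsilyl)ethyl (TMSE) ester benzoate ⇐ macrocyclic C1 alcohol.
2. The 11-membered carbocycle ⇐ open-chain epoxy enal ester, by forming one bond, C1–C11. A hydrogen atom is transferred to C10 of the prenyl terminus and the C11 centre adds to the C1 aldehyde. This is the bond made by the farnesyl 1,11-cyclization that leads to humulanes, done reductively so that C9–C10 is saturated and C1 carries its oxygen at once.
3. Epoxy enal ester ⇐ β-keto Weinreb amide, via (E)-enol triflate, carbonylation (C15) and amide-to-aldehyde reduction (C1).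
4. β-Keto amide ⇐ acetoacetamide dianion + (2R,3R)-epoxygeranyl triflate; the oxirane ⇐ Sharpless epoxidation of geraniol.
5. Ring order: oxirane first (step 1, fixes C6/C7 and the absolute configuration), carbocycle second (step 6, sets C1).

Assumption: the target SMILES is read as (1R,4E,6R,11R)-6-(benzoyloxy)-7,7,11-trimethyl-12-oxabicyclo[9.1.0]dodec-4-ene-4-carboxylic acid (trans-oxirane; ring carbons cis across the alkene); N-methoxy-N-methyl-3-oxobutanamide is taken as a purchasable catalogue compound; humulane locants are used in the text (C1 = benzoyloxy carbon, C2=C3 alkene, C15 = carboxyl carbon on C3, C6/C7 = oxirane carbons, C11 = gem-dimethyl carbon).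

## Route

Step 1
Reactants: 1 geraniol, (2E)-3,7-dimethylocta-2,6-dien-1-ol
Product: 2 (2R,3R)-2,3-epoxygeraniol, [(2R,3R)-3-methyl-3-(4-methylpent-3-en-1-yl)oxiran-2-yl]methanol
Conditions: t-BuOOH (1.5 equiv), Ti(OiPr)4 (5 mol%), D-(−)-diethyl tartrate (6 mol%), 4 Å MS, CH2Cl2, −20 °C
Reagents that add atoms: tert-butyl hydroperoxide, CC(C)(C)OO
Why: Sharpless asymmetric epoxidation: the allylic hydroxyl binds the titanium–tartrate–peroxide complex so that only the 2,3-alkene reacts, and the D-(−)-tartrate gives the (2R,3R)-oxirane (mirror image of the 2S,3S product that the L-(+)-ester gives with geraniol), which fixes C6 and C7 of the target.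

Step 2
Reactants: 2 (2R,3R)-2,3-epoxygeraniol; 3 N-methoxy-N-methyl-3-oxobutanamide
Product: 5 N-methoxy-N-methyl-5-[(2R,3R)-3-methyl-3-(4-methylpent-3-en-1-yl)oxiran-2-yl]-3-oxopentanamide, via epoxygeranyl triflate 4 (not isolated)
Conditions: 2, n-BuLi (1.0 equiv), Et2O, −78 °C; Tf2O (1.05 equiv), −78 °C, 15 min; then dianion of 3 [3 (1.5 equiv), LiN(i-Pr)2 (3.0 equiv), THF, 0 °C] added at −78 °C, → −30 °C; aq. NH4Cl
Reagents that add atoms: none
Why: O-triflation followed by Weiler-type γ-alkylation of a β-dicarbonyl dianion (SN2): the primary triflate is displaced at −78 °C far faster than the hindered trisubstituted oxirane can open, so the C4–C5 bond forms and both oxirane stereocentres are untouched.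

Step 3
Reactants: 5 N-methoxy-N-methyl-5-[(2R,3R)-3-methyl-3-(4-methylpent-3-en-1-yl)oxiran-2-yl]-3-oxopentanamide
Product: 6 (2E)-1-[methoxy(methyl)amino]-5-[(2R,3R)-3-methyl-3-(4-methylpent-3-en-1-yl)oxiran-2-yl]-1-oxopent-2-en-3-yl trifluoromethanesulfonate
Conditions: Tf2O (1.5 equiv), 25% aq. Me4NOH (5 equiv), toluene, 0 °C, 20 min
Reagents that add atoms: trifluoromethanesulfonic anhydride, O=S(=O)(OS(=O)(=O)C(F)(F)F)C(F)(F)F
Why: Stereoselective enol triflation of a β-dicarbonyl enolate under biphasic Schotten–Baumann conditions: with the non-chelating tetramethylammonium counter-ion the enolate reacts from its extended, dipole-minimized form, which puts OTf trans to the amide carbonyl, the C2=C3 geometry of the target (precedent is for β-keto esters, here extended to the amide).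

Step 4
Reactants: 6 (E)-enol triflate
Product: 7 2-(trimethylsilyl)ethyl (2E)-4-[methoxy(methyl)amino]-2-{2-[(2R,3R)-3-methyl-3-(4-methylpent-3-en-1-yl)oxiran-2-yl]ethyl}-4-oxobut-2-enoate
Conditions: CO (1 atm), Me3SiCH2CH2OH (5 equiv), Pd(OAc)2 (5 mol%), PPh3 (10 mol%), Et3N (2 equiv), DMF, 50 °C
Reagents that add atoms: carbon monoxide, [C-]#[O+]; 2-(trimethylsilyl)ethanol, C[Si](C)(C)CCO
Why: Palladium-catalysed alkoxycarbonylation of a vinyl triflate (oxidative addition to zerovalent palladium, CO insertion, alcoholysis) keeps the alkene geometry and installs C15 as an ester that fluoride can remove later without touching a benzoate.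

Step 5
Reactants: 7 Weinreb amide TMSE ester
Product: 8 2-(trimethylsilyl)ethyl (2E)-2-{2-[(2R,3R)-3-methyl-3-(4-methylpent-3-en-1-yl)oxiran-2-yl]ethyl}-4-oxobut-2-enoate
Conditions: i-Bu2AlH (1.2 equiv), THF, −78 °C, 30 min; aq. potassium sodium tartrate
Reagents that add atoms: none
Why: Weinreb amide reduction: hydride addition stops at the chelated tetrahedral aluminium intermediate, which gives the aldehyde only on work-up, while the α-branched TMSE ester and the oxirane are inert at −78 °C.

Step 6
Reactants: 8 open-chain epoxy enal TMSE ester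
Product: 10 2-(trimethylsilyl)ethyl (1R,4E,6R,11R)-6-hydroxy-7,7,11-trimethyl-12-oxabicyclo[9.1.0]dodec-4-ene-4-carboxylate, via phenylsilyl ether 9 (not isolated)
Conditions: [N,N′-bis(3,5-di-tert-butylsalicylidene)-1,2-cyclohexanediaminato]cobalt (divalent cobalt, 10 mol%), CrCl3(thf)3 (50 mol%), PhSiH3 (2.5 equiv), THF, 23 °C, 8 added over 12 h by syringe pump (final 2 mM); then aq. NaHCO3, MeOH, 0 °C
Reagents that add atoms: none
Why: Proposed new method: a macrocyclizing variant of cobalt-hydride hydrogen-atom-transfer/chromium dual catalysis, whose closest known reaction type is the intermolecular branch-selective MHAT–chromium coupling of unactivated alkenes with aldehydes (and, for ring size, Nozaki–Hiyama–Kishi macrocyclization): the trivalent cobalt hydride formed from the salen complex and PhSiH3 delivers H• to C10 of the only electron-rich alkene, the tertiary C11 radical is trapped by divalent chromium (electron relay from the divalent cobalt left after HAT to trivalent chromium closes both cycles) and the alkylchromium adds 1,2 to the chromium-bound C1 aldehyde, Si–H/Cr–O exchange releasing silyl ether 9; the cis placement of C1 and C4 on C2=C3 and the gem-dimethyl group favour closure, and C1 is set under substrate control by the (6R,7R)-oxirane in a transition state that keeps the chromium-bound oxygen and the oxirane oxygen on the outside of the forming ring, from which the (1R) alcohol is expected as the major, chromatographically separable epimer (this selectivity is a prediction, not a demonstrated result).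

Step 7
Reactants: 10 macrocyclic C1 alcohol
Product: 11 2-(trimethylsilyl)ethyl (1R,4E,6R,11R)-6-(benzoyloxy)-7,7,11-trimethyl-12-oxabicyclo[9.1.0]dodec-4-ene-4-carboxylate
Conditions: BzCl (3 equiv), pyridine (6 equiv), DMAP (0.3 equiv), CH2Cl2, 0 → 35 °C
Reagents that add atoms: benzoyl chloride, O=C(Cl)c1ccccc1
Why: DMAP-catalysed acylation (nucleophilic catalysis through the N-benzoylpyridinium ion) esterifies the hindered allylic alcohol at oxygen, so the C1–O bond and the C1 configuration are retained.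

Step 8
Reactants: 11 benzoate TMSE ester
Product: 12 (1R,4E,6R,11R)-6-(benzoyloxy)-7,7,11-trimethyl-12-oxabicyclo[9.1.0]dodec-4-ene-4-carboxylic acid (target)
Conditions: Bu4NF (3 equiv), THF, 0 → 23 °C; cold pH 3 H3PO4/NaH2PO4 buffer
Reagents that add atoms: none
Why: Fluoride-induced β-elimination of the 2-(trimethylsilyl)ethyl ester releases the carboxylate, ethylene and Me3SiF without hydrolysing the benzoate, and the cold buffered work-up gives the acid without acid-catalysed opening of the oxirane.

## Compound list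

1 | geraniol, (2E)-3,7-dimethylocta-2,6-dien-1-ol | CC(C)=CCC/C(C)=C/CO | starting material
2 | [(2R,3R)-3-methyl-3-(4-methylpent-3-en-1-yl)oxiran-2-yl]methanol | CC(C)=CCC[C@@]1(C)O[C@@H]1CO | intermediate
3 | N-methoxy-N-methyl-3-oxobutanamide | CC(=O)CC(=O)N(C)OC | starting material
4 | [(2R,3R)-3-methyl-3-(4-methylpent-3-en-1-yl)oxiran-2-yl]methyl trifluoromethanesulfonate | CC(C)=CCC[C@@]1(C)O[C@@H]1COS(=O)(=O)C(F)(F)F | intermediate
5 | N-methoxy-N-methyl-5-[(2R,3R)-3-methyl-3-(4-methylpent-3-en-1-yl)oxiran-2-yl]-3-oxopentanamide | CC(C)=CCC[C@@]1(C)O[C@@H]1CCC(=O)CC(=O)N(C)OC | intermediate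
6 | (2E)-1-[methoxy(methyl)amino]-5-[(2R,3R)-3-methyl-3-(4-methylpent-3-en-1-yl)oxiran-2-yl]-1-oxopent-2-en-3-yl trifluoromethanesulfonate | CC(C)=CCC[C@@]1(C)O[C@@H]1CC/C(OS(=O)(=O)C(F)(F)F)=C\C(=O)N(C)OC | intermediate
7 | 2-(trimethylsilyl)ethyl (2E)-4-[methoxy(methyl)amino]-2-{2-[(2R,3R)-3-methyl-3-(4-methylpent-3-en-1-yl)oxiran-2-yl]ethyl}-4-oxobut-2-enoate | CC(C)=CCC[C@@]1(C)O[C@@H]1CC/C(C(=O)OCC[Si](C)(C)C)=C\C(=O)N(C)OC | intermediate
8 | 2-(trimethylsilyl)ethyl (2E)-2-{2-[(2R,3R)-3-methyl-3-(4-methylpent-3-en-1-yl)oxiran-2-yl]ethyl}-4-oxobut-2-enoate | CC(C)=CCC[C@@]1(C)O[C@@H]1CC/C(C(=O)OCC[Si](C)(C)C)=C\C=O | intermediate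
9 | 2-(trimethylsilyl)ethyl (1R,4E,6R,11R)-7,7,11-trimethyl-6-[(phenylsilyl)oxy]-12-oxabicyclo[9.1.0]dodec-4-ene-4-carboxylate | CC1(C)CCC[C@@]2(C)O[C@@H]2CC/C(C(=O)OCC[Si](C)(C)C)=C\[C@H]1O[SiH2]c1ccccc1 | intermediate
10 | 2-(trimethylsilyl)ethyl (1R,4E,6R,11R)-6-hydroxy-7,7,11-trimethyl-12-oxabicyclo[9.1.0]dodec-4-ene-4-carboxylate | CC1(C)CCC[C@@]2(C)O[C@@H]2CC/C(C(=O)OCC[Si](C)(C)C)=C\[C@H]1O | intermediate
11 | 2-(trimethylsilyl)ethyl (1R,4E,6R,11R)-6-(benzoyloxy)-7,7,11-trimethyl-12-oxabicyclo[9.1.0]dodec-4-ene-4-carboxylate | CC1(C)CCC[C@@]2(C)O[C@@H]2CC/C(C(=O)OCC[Si](C)(C)C)=C\[C@H]1OC(=O)c1ccccc1 | intermediate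
12 | (1R,4E,6R,11R)-6-(benzoyloxy)-7,7,11-trimethyl-12-oxabicyclo[9.1.0]dodec-4-ene-4-carboxylic acid | CC1(C)CCC[C@@]2(C)O[C@@H]2CC/C(C(=O)O)=C\[C@H]1OC(=O)c1ccccc1 | target

## Step count and risks

Total step count: 8. Longest linear sequence: 8 steps (1 → 12).

Three steps most likely to fail:

**Step 6 (ring closure).** It is unprecedented as a macrocyclization. The cobalt hydride may also reduce the electron-poor enal alkene or the aldehyde. The tertiary C11 radical may add to C2 (10-membered Giese product) or be reduced before chromium captures it. Trivalent chromium may open the oxirane. The C1 epimer ratio is only predicted. The fallback sets out from 7 and comes back at 10, and closes the same C1–C11 bond with an allyl nucleophile instead of a radical-derived alkylchromium.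
- Sensitized photo-oxygenation of the prenyl terminus of 7 (O2, tetraphenylporphyrin, hν, CH2Cl2, 0 °C; then PPh3) gives, after separation from its secondary regioisomer, the tertiary allylic alcohol F1.
- Reduction of the Weinreb amide (i-Bu2AlH, 2.3 equiv, THF, −78 °C) gives the hydroxy aldehyde F2.
- Umpolung allylation (Pd(PPh3)4, Et3B, THF, 5 mM, 23 °C) ionizes the allylic alcohol on zerovalent palladium and passes the allyl unit to boron. The allylborane adds to the aldehyde through its more substituted terminus C11 in a six-membered transition state, giving the 8,9-unsaturated macrocyclic alcohol F3.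
- Diimide (2-nitrobenzenesulfonohydrazide, Et3N, CH2Cl2) saturates only the disubstituted C9=C10 alkene and leaves the trisubstituted enoate, giving 10.

**Step 3 (E-selective enol triflation).** The E/Z control is known for β-keto esters but not for this β-keto amide, and Tf2O may attack the oxirane. The fallback sets out from 5 and comes back at 8, and replaces kinetic control by thermodynamic control.
- Chelation-controlled triflation (LiOTf, Et3N, Tf2O, CH2Cl2, −78 °C) gives the (Z)-enol triflate F4.
- The same carbonylation as in step 4 gives the (Z)-amide ester F5.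
- Reduction with i-Bu2AlH at −78 °C gives the (Z)-aldehyde F6.
- Catalytic I2 (5 mol%, CH2Cl2, daylight) equilibrates F6 to the more stable isomer with formyl trans to the ester, which is 8.

**Step 2 (triflate alkylation).** The in-situ epoxy triflate may decompose before it is alkylated, or the dianion may attack the oxirane. The fallback sets out from 2 and comes back at 5, and makes the C4–C5 bond by carbonyl addition instead of SN2 displacement.
- Parikh–Doering oxidation (SO3·pyridine, DMSO, i-Pr2NEt) gives the epoxy aldehyde F7.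
- Addition of the dianion of 3 (THF, −78 °C) gives the hydroxy keto amide F8 as an inconsequential epimer mixture.
- Mesylation–elimination (MsCl, excess Et3N, CH2Cl2, 0 → 23 °C) gives the (E)-enone F9.
- Diimide (2-nitrobenzenesulfonohydrazide, Et3N) reduces the conjugated disubstituted alkene only and gives 5.

Further compounds
F1 | step 6 | 2-(trimethylsilyl)ethyl (2E)-2-{2-[(2R,3R)-3-[(2E)-4-hydroxy-4-methylpent-2-en-1-yl]-3-methyloxiran-2-yl]ethyl}-4-[methoxy(methyl)amino]-4-oxobut-2-enoate | CC(C)(O)/C=C/C[C@@]1(C)O[C@@H]1CC/C(C(=O)OCC[Si](C)(C)C)=C\C(=O)N(C)OC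
F2 | step 6 | 2-(trimethylsilyl)ethyl (2E)-2-{2-[(2R,3R)-3-[(2E)-4-hydroxy-4-methylpent-2-en-1-yl]-3-methyloxiran-2-yl]ethyl}-4-oxobut-2-enoate | CC(C)(O)/C=C/C[C@@]1(C)O[C@@H]1CC/C(C(=O)OCC[Si](C)(C)C)=C\C=O
F3 | step 6 | 2-(trimethylsilyl)ethyl (1R,4E,6R,8E,11R)-6-hydroxy-7,7,11-trimethyl-12-oxabicyclo[9.1.0]dodeca-4,8-diene-4-carboxylate | CC1(C)/C=C/C[C@@]2(C)O[C@@H]2CC/C(C(=O)OCC[Si](C)(C)C)=C\[C@H]1O
F4 | step 3 | (2Z)-1-[methoxy(methyl)amino]-5-[(2R,3R)-3-methyl-3-(4-methylpent-3-en-1-yl)oxiran-2-yl]-1-oxopent-2-en-3-yl trifluoromethanesulfonate | CC(C)=CCC[C@@]1(C)O[C@@H]1CC/C(OS(=O)(=O)C(F)(F)F)=C/C(=O)N(C)OC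
F5 | step 3 | 2-(trimethylsilyl)ethyl (2Z)-4-[methoxy(methyl)amino]-2-{2-[(2R,3R)-3-methyl-3-(4-methylpent-3-en-1-yl)oxiran-2-yl]ethyl}-4-oxobut-2-enoate | CC(C)=CCC[C@@]1(C)O[C@@H]1CC/C(C(=O)OCC[Si](C)(C)C)=C/C(=O)N(C)OC
F6 | step 3 | 2-(trimethylsilyl)ethyl (2Z)-2-{2-[(2R,3R)-3-methyl-3-(4-methylpent-3-en-1-yl)oxiran-2-yl]ethyl}-4-oxobut-2-enoate | CC(C)=CCC[C@@]1(C)O[C@@H]1CC/C(C(=O)OCC[Si](C)(C)C)=C/C=O
F7 | step 2 | (2S,3R)-3-methyl-3-(4-methylpent-3-en-1-yl)oxirane-2-carbaldehyde | CC(C)=CCC[C@@]1(C)O[C@@H]1C=O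
F8 | step 2 | 5-hydroxy-N-methoxy-N-methyl-5-[(2R,3R)-3-methyl-3-(4-methylpent-3-en-1-yl)oxiran-2-yl]-3-oxopentanamide (both C5 epimers) | CC(C)=CCC[C@@]1(C)O[C@@H]1C(O)CC(=O)CC(=O)N(C)OC
F9 | step 2 | (4E)-N-methoxy-N-methyl-5-[(2R,3R)-3-methyl-3-(4-methylpent-3-en-1-yl)oxiran-2-yl]-3-oxopent-4-enamide | CC(C)=CCC[C@@]1(C)O[C@@H]1/C=C/C(=O)CC(=O)N(C)OC
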